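(The runs were computed for an exercise, noise included.)

Follow the target.

| setting | winter | summer | spring | blue | ochre | amber | red |
|---|---|---|---|---|---|---|---|
| substrate | 0.046 M | 0.046 M | 0.047 M | 0.046 M | 0.046 M | 0.046 M | 0.060 M |
| partner | 0.040 M (fed, over 4.0 min) | 0.15 M (fed, over 4.0 min) | 0.0552 M (fed, over 4.0 min) | 0.200 M (fed, over 4.0 min) | 0.0552 M (fed, over 15 min) | 0.0552 M (fed, over 4.0 min) | 0.0552 M (fed, over 4.0 min) |
| protic impurity | 0.0138 M | 0.0138 M | 0.0138 M | 0.0138 M | 0.0138 M | 0.0138 M | 0.0400 M |
| temperature | −10 °C | 10 °C | −10 °C | −5 °C | 5 °C | 25 °C | 25 °C |
| remark | run made earlier | run made earlier | run made earlier |  |  |  |  |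
| time |  |  |  | 8.0 min | 8.0 min | 8.0 min | 8.0 min |

- winter (time / min: target / %, over-reaction product / %): 2.50: 0, 3; 5.00: 2, 0; 8.00: 7, 1; 15.0: 12, 0; 30.0: 20, 2
- summer (time / min: target / %, over-reaction product / %): 2.00: 6, 3; 5.00: 28, 2; 6.00: 43, 8; 10.0: 50, 11; 12.0: 48, 13
- spring (time / min: target / %, over-reaction product / %): 3.00: 3, 0; 8.00: 8, 0; 15.0: 14, 2; 25.0: 22, 0; 30.0: 22, 3

(standard deviation of a reading: 2 percentage points)

- ranking by share of target in all that became target or over-reaction product, from high to low, at 8.0 min (blue / ochre / amber / red)
- the share of target in all that became target or over-reaction product of the flask you put first, at 8.0 min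
- the share of target in all that became target or over-reaction product of the flask you put last, at 8.0 min

- percentages count the whole charge, also what has not yet gone in
- no earlier run changes the charge of protic impurity; that part of a forecast is a guess

Build the flask one process at a time, starting with the main step. In blue, substrate is the reagent charged in the smaller amount, the limiting reagent, and its balance reads: substrate left, plus target, plus over-reaction product, equals the charge. The main step is substrate and partner giving target; with that step on its own, over-reaction product stays at zero and the share of target stands at 100%.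

Now add a second process, which is my assumption: target passes on to over-reaction product at a steady fraction per minute, the ageing rate κ. Over-reaction product is then κ times the area under the target curve, so the last over-reaction reading divided by that area gives κ. The summer run at 10 °C gives 0.0345 min⁻¹. The spring run at −10 °C gives 0.00752 min⁻¹, but that rests on a reading of 3% with a scatter of 2 percentage points, so it is rough. Taking ln κ as straight in temperature gives 0.0110 min⁻¹ for blue, 0.0236 min⁻¹ for ochre, and 0.108 min⁻¹ for amber and red. I assume that target is born at a steady pace, which gives it a mean age τ of half the elapsed time, here 4.00 min, so I take the share as 1/(1 + κτ), with no partner in it.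

Add the rest: protic impurity takes partner. In my reckoning that slows the birth of target, and I assume that target and over-reaction product shrink together, so my number stays put. This is a guess, since no earlier run changes the impurity charge. I reckon blue 95.8%, ochre 91.4%, and amber and red tied at 69.8%.

The forecast differs from this. Holding that “The share depends mainly on conversion at 8 min”, it gave ochre > red > blue > amber, with 99% on top and 90% last.

The flask gives blue > ochre > amber > red: blue 98.2%, ochre 94.2%, amber 38.6%, red 34.2%.

    substrate + partner ⇌ target + by-product (K = 0.310, k = 0.0590 L mol⁻¹ s⁻¹, Ea = 49.0 kJ mol⁻¹, ΔH = −21.0 kJ mol⁻¹)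
    target → over-reaction product (k = 0.00430 s⁻¹, Ea = 86.0 kJ mol⁻¹)
    partner + protic impurity → quenched reagent (k = 0.410 L mol⁻¹ s⁻¹, Ea = 58.0 kJ mol⁻¹)
    (constants at 25 °C)

Take the neighbour of blue with 0.80 M of partner, at the same temperature and time. The reckoning carries over unchanged: 0.0345 min⁻¹ scaled to −5 °C, with τ of 4.00 min, gives 95.8%, the same number I reckoned for blue. The neighbour flask holds 78.6% target where blue holds 33.5%, and 1.75% over-reaction product where blue holds 0.617%, so its share comes to 97.8%.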